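The last substrate reading of the midnight run stood higher than the first, 25.4 % at 25.0 h against 24.6 % at 2.00 h, a gap close to the scatter, so between those two readings that run showed no fall.

| flask | substrate | reagent | other conformer | remark | time |
|---|---|---|---|---|---|
| midnight | 20 mM | 10 mM | 2.5 mM | run made earlier |  |
| dawn | 20 mM | 10 mM | 3.8 mM | run made earlier |  |
| noon | 30 mM | 10 mM | 5 mM | run made earlier |  |
| flask | 20 mM | 10.0 mM | 5.00 mM |  | 25 h |

- midnight (time / h: substrate / %, target / %): 2.00: 24.6, 10.4; 3.00: 24.9, 9.4; 6.00: 25.4, 10.0; 10.0: 25.2, 9.1; 15.0: 23.9, 9.8; 25.0: 25.4, 9.8
- dawn (time / h: substrate / %, target / %): 4.00: 25.1, 8.2; 8.00: 24.8, 8.4; 12.0: 25.8, 8.6; 15.0: 24.6, 8.8; 20.0: 25.7, 8.0; 25.0: 25.2, 9.2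
- noon (time / h: substrate / %, target / %): 5.00: 31.1, 6.8; 10.0: 30.3, 6.2; 15.0: 30.2, 7.5; 20.0: 31.0, 6.8; 25.0: 30.8, 7.1

(standard deviation of a reading: 0.5 percentage points)

- what was read earlier has a scatter of 0.5 percentage points, one standard deviation
- in a conversion other conformer counts as not yet reacted

* how much of the substrate and other conformer together has reacted by 25 h
* how much target there is at 25 h, in percent of the substrate and other conformer together charged
* how much other conformer there is at 25 h, in percent of the substrate and other conformer together charged

What looked contradictory was this: at its last reading the midnight run held 5.71 mM of substrate, yet its target came to 2.21 mM from 10 mM of reagent charged. I cleared this up by counting turnovers. I supposed that each reagent turned over took one unit from the pool of substrate and other conformer, that target was one of several ends, and that reagent was the limiting reagent. The pool then left, divided by the last substrate reading, came to 2.19 at midnight, 2.30 at dawn and 2.32 at noon, close together across different charges, as two conformers in equilibrium would give. So I carried the turnover ceiling, c(reagent) charged over c(substrate) plus c(other conformer) charged, 40.0 % for the flask, and committed to that as its conversion.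

The forecast, which called the reagent not found in target “the rest an unseen by-product”, gave 40 % reacted, 7.5 % target and 33.7 % other conformer.

The flask gave 37.1 % reacted, 7.82 % target and 36.7 % other conformer.

    2 reagent → self-condensation product (k = 5.90 /M/min)
    substrate ⇌ other conformer (K = 1.40, k = 0.370 /min)
    substrate + reagent → target (k = 11.0 /M/min)
    reagent + other conformer → isomer of the product (k = 96.0 /M/min)

The flask ended 2.9 percentage points under its ceiling of 40.0 %, with reagent at 0 % of its charge at 25.0 h. In the run where reagent was kept from being used up, the same flask reached 100 % instead of 37.1 %, so the using up of reagent was the main reason for the stop. For the neighbour flask, charged like the flask except for 8.0 mM of substrate, the ceiling was 76.9 %, and that flask reached 67.8 %.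

The numbers in the tables were generated by integration with constants of no real substance; noise was put on by code.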